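**Plan**
1. Retrosynthesis: the five phenols are freed last (benzyl ethers); the C-2–aryl bond of the flavanone is cut (asymmetric conjugate arylation of a 3-arylchromone); then C-3 is excised together with its aryl group, cutting C2–C3 and C3–C4 at once.
2. Enabling feature: C-3 of the pyranone sits between the ketone carbon C-4 and the oxygen-bearing C-2 and carries only H and C-3′ of the flavone B ring, so it is an aryl carbene carbon. What remains (O1, C-2, C-4, C-4a, C-8a) is the furan ring of a 3-silyloxybenzofuran, whose enol-ether double bond is the carbene acceptor.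
3. Forward: the flavone pyranone is made first (Claisen–Schmidt, oxidative cyclisation), then nitrile → amidine → chlorodiazirine. The carbene carbon enters the five-membered furan ring, which becomes the six-membered chromone ring while the interflavonoid C3–C3′ bond forms in the same event. Conjugate arylation then saturates the ring.
4. Stereochemistry: C-2 (S) comes from the chiral rhodium catalyst (aryl to the Re face of C-2); C-3 (R) follows by equilibration of the acidic α-aryl ketone centre to the 2,3-trans isomer.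

Key step: step 9

Remark: the target descriptors are read as (2S,3R), which is the 2,3-trans isomer; compounds 1, 4, 6 and 17 are taken as commercially available.

**Step 1**
Reactants: 1 4,6-dihydroxy-1-benzofuran-3(2H)-one
Product: 2 4,6-bis(benzyloxy)-1-benzofuran-3(2H)-one
Conditions: BnBr (2.2 equiv), K2CO3, DMF, rt
Reagents that add atoms: benzyl bromide BrCc1ccccc1
Why: Williamson O-benzylation of both phenols under mild carbonate conditions should outpace C-2 alkylation of the coumaranone.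

**Step 2**
Reactants: 2 4,6-bis(benzyloxy)-1-benzofuran-3(2H)-one
Product: 3 tert-butyl{[4,6-bis(benzyloxy)-1-benzofuran-3-yl]oxy}dimethylsilane
Conditions: TBSOTf, Et3N, CH2Cl2, 0 °C
Reagents that add atoms: tert-butyldimethylsilyl trifluoromethanesulfonate CC(C)(C)[Si](C)(C)OS(=O)(=O)C(F)(F)F
Why: Silyl enol ether formation by soft enolisation traps the enol tautomer as the aromatic 3-silyloxybenzofuran, the electron-rich enol ether needed for step 9.

**Step 3**
Reactants: 4 1-(2,6-dihydroxy-4-methoxyphenyl)ethan-1-one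
Product: 5 1-[2-(benzyloxy)-6-hydroxy-4-methoxyphenyl]ethan-1-one
Conditions: BnBr (1.05 equiv), K2CO3, acetone, reflux
Reagents that add atoms: benzyl bromide BrCc1ccccc1
Why: Williamson etherification stops at the mono-ether because the second ortho hydroxyl is held in a hydrogen bond to the ketone, and it is needed free for the later pyranone closure.

**Step 4**
Reactants: 6 5-formyl-2-hydroxybenzonitrile
Product: 7 2-(benzyloxy)-5-formylbenzonitrile
Conditions: BnBr, K2CO3, DMF, rt
Reagents that add atoms: benzyl bromide BrCc1ccccc1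
Why: Williamson benzylation of the acidic cyanophenol should be clean.

**Step 5**
Reactants: 5 1-[2-(benzyloxy)-6-hydroxy-4-methoxyphenyl]ethan-1-one, 7 2-(benzyloxy)-5-formylbenzonitrile
Product: 8 (E)-1-[2-(benzyloxy)-6-hydroxy-4-methoxyphenyl]-3-[4-(benzyloxy)-3-cyanophenyl]prop-2-en-1-one
Conditions: KOH, EtOH, rt
Reagents that add atoms: none
Why: Claisen–Schmidt condensation of the methyl ketone with the non-enolisable aldehyde should give the E-chalcone, the nitrile being stable to ethanolic hydroxide at room temperature.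

**Step 6**
Reactants: 8 (E)-1-[2-(benzyloxy)-6-hydroxy-4-methoxyphenyl]-3-[4-(benzyloxy)-3-cyanophenyl]prop-2-en-1-one
Product: 9 2-(benzyloxy)-5-[5-(benzyloxy)-7-methoxy-4-oxo-4H-chromen-2-yl]benzonitrile
Conditions: I2 (10 mol%), DMSO, 120 °C
Reagents that add atoms: none
Why: Iodine-catalysed oxidative cyclisation of a 2′-hydroxychalcone (oxa-Michael closure, iodination/elimination, DMSO as terminal oxidant) should give the flavone.

**Step 7**
Reactants: 9 2-(benzyloxy)-5-[5-(benzyloxy)-7-methoxy-4-oxo-4H-chromen-2-yl]benzonitrile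
Product: 11 2-(benzyloxy)-5-[5-(benzyloxy)-7-methoxy-4-oxo-4H-chromen-2-yl]benzenecarboximidamide hydrochloride, via lithium N,N'-bis(trimethylsilyl)amidinate 10 (not isolated)
Conditions: LiHMDS, THF, 0 °C → rt; then HCl (dioxane), 0 °C
Reagents that add atoms: lithium bis(trimethylsilyl)amide [Li]N([Si](C)(C)C)[Si](C)(C)C; hydrogen chloride Cl
Why: Addition of the silylamide to the nitrile and N-desilylation with HCl is the standard amidine synthesis, and the flavone offers no acidic C–H and only a fully substituted β-carbon to the bulky amide.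

**Step 8**
Reactants: 11 2-(benzyloxy)-5-[5-(benzyloxy)-7-methoxy-4-oxo-4H-chromen-2-yl]benzenecarboximidamide hydrochloride
Product: 12 5-(benzyloxy)-2-[4-(benzyloxy)-3-(3-chloro-3H-diazirin-3-yl)phenyl]-7-methoxy-4H-chromen-4-one
Conditions: aq. NaOCl, LiCl, DMSO–CH2Cl2, 0 °C → rt, dark; used directly
Reagents that add atoms: sodium hypochlorite [Na+].[O-]Cl; lithium chloride [Li+].[Cl-]
Why: Graham reaction (double N-chlorination, base-induced N–N closure, chloride exchange) should give the 3-chloro-3-aryl-3H-diazirine, the basic medium keeping hypochlorite from chlorinating the alkoxy-arenes.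

**Step 9**
Reactants: 12 5-(benzyloxy)-2-[4-(benzyloxy)-3-(3-chloro-3H-diazirin-3-yl)phenyl]-7-methoxy-4H-chromen-4-one, 3 tert-butyl{[4,6-bis(benzyloxy)-1-benzofuran-3-yl]oxy}dimethylsilane
Product: 16 5,7-bis(benzyloxy)-3-{2-(benzyloxy)-5-[5-(benzyloxy)-7-methoxy-4-oxo-4H-chromen-2-yl]phenyl}-4H-chromen-4-one, via aryl(chloro)carbene 13 (not isolated), via chlorocyclopropane adduct 14 (not isolated), via 4-silyloxybenzopyrylium chloride 15 (not isolated)
Conditions: 3 (3 equiv), Na2CO3, MeCN–PhCF3, 55 °C, dark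
Reagents that add atoms: none
Why: Proposed new method: thermolysis of the chlorodiazirine should release N2 and the singlet aryl(chloro)carbene 13, which adds in a [2+1] fashion to the C2=C3 enol-ether π bond of 3; the gem-chlorocyclopropane 14 is then set up for a disrotatory cyclopropyl-to-allyl opening in which chloride leaves and the old C2–C3 σ bond breaks, pushed by the lone pairs of the ring oxygen and the silyloxy group, to give the aromatic benzopyrylium 15, from which chloride takes the silyl group to unveil the chromone. The closest known reaction type is the Ciamician–Dennstedt-type carbon-atom insertion of aryl(chloro)carbenes from chlorodiazirines into indoles, pyrroles and indenes, together with the dihalocarbene ring expansion of cyclic silyl enol ethers and of benzofurans. The only ring closed is the transient cyclopropane ([2+1] cheletropic addition); the six-membered pyranone ring is not closed but arises from the five-membered furan ring by this one-carbon expansion, so the inserted carbon necessarily ends between C-2 and C-4 and brings the flavone aryl group with it. No stereocentre survives the step (the cyclopropane centres are destroyed on opening); C-2 and C-3 are set in step 10. The selectivity needed is chemoselectivity of the carbene for the enol ether over C–H insertion into its own ortho benzyloxy CH2 group, over the flavone and over the alkoxy-arenes, which the high nucleophilicity of the silyloxybenzofuran double bond, used in excess and at high concentration, should secure.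

**Step 10**
Reactants: 16 5,7-bis(benzyloxy)-3-{2-(benzyloxy)-5-[5-(benzyloxy)-7-methoxy-4-oxo-4H-chromen-2-yl]phenyl}-4H-chromen-4-one, 17 [4-(benzyloxy)phenyl]boronic acid
Product: 19 (2S,3R)-5,7-bis(benzyloxy)-2-[4-(benzyloxy)phenyl]-3-{2-(benzyloxy)-5-[5-(benzyloxy)-7-methoxy-4-oxo-4H-chromen-2-yl]phenyl}-2,3-dihydro-4H-chromen-4-one, via (2S,3S)-cis epimer 18 (not isolated)
Conditions: [RhCl(C2H4)2]2 (3 mol%), chiral electron-poor biaryl bisphosphine (MeO-F12-BIPHEP type, 6.5 mol%), aq. KOH (cat.), toluene–H2O, 40 °C; then Et3N, CH2Cl2, rt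
Reagents that add atoms: none
Why: Hayashi–Miyaura rhodium-catalysed asymmetric 1,4-addition of the arylboronic acid to the 2-unsubstituted chromone (the flavone β-carbon is fully substituted and should not react) sets 2S by ligand-controlled delivery of the aryl group to the Re face of C-2, the ligand antipode being fixed on a model isoflavone, and the acidic C-3 centre then equilibrates under amine base to the more stable 2,3-trans arrangement (3R).

**Step 11**
Reactants: 19 (2S,3R)-5,7-bis(benzyloxy)-2-[4-(benzyloxy)phenyl]-3-{2-(benzyloxy)-5-[5-(benzyloxy)-7-methoxy-4-oxo-4H-chromen-2-yl]phenyl}-2,3-dihydro-4H-chromen-4-one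
Product: 20 (2S,3R)-5,7-dihydroxy-3-[2-hydroxy-5-(5-hydroxy-7-methoxy-4-oxo-4H-chromen-2-yl)phenyl]-2-(4-hydroxyphenyl)-2,3-dihydro-4H-chromen-4-one
Conditions: H2 (1 atm), 10% Pd/C, EtOAc–MeOH, rt
Reagents that add atoms: none
Why: Hydrogenolysis of the five aryl benzyl ethers over palladium under neutral conditions should free all phenols without touching the flavone double bond, the ketones, the methyl ether or the C-2/C-3 stereocentres.

**Compound list**
1 | 4,6-dihydroxy-1-benzofuran-3(2H)-one | O=C1COc2cc(O)cc(O)c12 | starting material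
2 | 4,6-bis(benzyloxy)-1-benzofuran-3(2H)-one | O=C1COc2cc(OCc3ccccc3)cc(OCc3ccccc3)c12 | intermediate
3 | tert-butyl{[4,6-bis(benzyloxy)-1-benzofuran-3-yl]oxy}dimethylsilane | CC(C)(C)[Si](C)(C)Oc1coc2cc(OCc3ccccc3)cc(OCc3ccccc3)c12 | intermediate
4 | 1-(2,6-dihydroxy-4-methoxyphenyl)ethan-1-one | CC(=O)c1c(O)cc(OC)cc1O | starting material
5 | 1-[2-(benzyloxy)-6-hydroxy-4-methoxyphenyl]ethan-1-one | CC(=O)c1c(O)cc(OC)cc1OCc1ccccc1 | intermediate
6 | 5-formyl-2-hydroxybenzonitrile | N#Cc1cc(C=O)ccc1O | starting material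
7 | 2-(benzyloxy)-5-formylbenzonitrile | N#Cc1cc(C=O)ccc1OCc1ccccc1 | intermediate
8 | (E)-1-[2-(benzyloxy)-6-hydroxy-4-methoxyphenyl]-3-[4-(benzyloxy)-3-cyanophenyl]prop-2-en-1-one | COc1cc(O)c(C(=O)/C=C/c2ccc(OCc3ccccc3)c(C#N)c2)c(OCc2ccccc2)c1 | intermediate
9 | 2-(benzyloxy)-5-[5-(benzyloxy)-7-methoxy-4-oxo-4H-chromen-2-yl]benzonitrile | COc1cc(OCc2ccccc2)c2c(=O)cc(-c3ccc(OCc4ccccc4)c(C#N)c3)oc2c1 | intermediate
10 | lithium N,N'-bis(trimethylsilyl)-2-(benzyloxy)-5-[5-(benzyloxy)-7-methoxy-4-oxo-4H-chromen-2-yl]benzenecarboximidamidate (formed in situ) | COc1cc(OCc2ccccc2)c2c(=O)cc(-c3ccc(OCc4ccccc4)c(C(=N[Si](C)(C)C)N([Li])[Si](C)(C)C)c3)oc2c1 | intermediate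
11 | 2-(benzyloxy)-5-[5-(benzyloxy)-7-methoxy-4-oxo-4H-chromen-2-yl]benzenecarboximidamide hydrochloride | COc1cc(OCc2ccccc2)c2c(=O)cc(-c3ccc(OCc4ccccc4)c(C(N)=[NH2+])c3)oc2c1.[Cl-] | intermediate
12 | 5-(benzyloxy)-2-[4-(benzyloxy)-3-(3-chloro-3H-diazirin-3-yl)phenyl]-7-methoxy-4H-chromen-4-one | COc1cc(OCc2ccccc2)c2c(=O)cc(-c3ccc(OCc4ccccc4)c(C4(Cl)N=N4)c3)oc2c1 | intermediate
13 | {2-(benzyloxy)-5-[5-(benzyloxy)-7-methoxy-4-oxo-4H-chromen-2-yl]phenyl}(chloro)carbene (formed in situ) | COc1cc(OCc2ccccc2)c2c(=O)cc(-c3ccc(OCc4ccccc4)c([C]Cl)c3)oc2c1 | intermediate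
14 | chlorocyclopropane adduct of 13 across C2=C3 of 3, a 1-chloro-1-aryl-6b-silyloxy-1a,6b-dihydro-1H-cyclopropa[b]benzofuran (formed in situ, configuration not defined) | COc1cc(OCc2ccccc2)c2c(=O)cc(-c3ccc(OCc4ccccc4)c(C4(Cl)C5Oc6cc(OCc7ccccc7)cc(OCc7ccccc7)c6C45O[Si](C)(C)C(C)(C)C)c3)oc2c1 | intermediate
15 | 5,7-bis(benzyloxy)-3-{2-(benzyloxy)-5-[5-(benzyloxy)-7-methoxy-4-oxo-4H-chromen-2-yl]phenyl}-4-[(tert-butyldimethylsilyl)oxy]chromenylium chloride (formed in situ) | COc1cc(OCc2ccccc2)c2c(=O)cc(-c3ccc(OCc4ccccc4)c(-c4c[o+]c5cc(OCc6ccccc6)cc(OCc6ccccc6)c5c4O[Si](C)(C)C(C)(C)C)c3)oc2c1.[Cl-] | intermediate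
16 | 5,7-bis(benzyloxy)-3-{2-(benzyloxy)-5-[5-(benzyloxy)-7-methoxy-4-oxo-4H-chromen-2-yl]phenyl}-4H-chromen-4-one | COc1cc(OCc2ccccc2)c2c(=O)cc(-c3ccc(OCc4ccccc4)c(-c4coc5cc(OCc6ccccc6)cc(OCc6ccccc6)c5c4=O)c3)oc2c1 | intermediate
17 | [4-(benzyloxy)phenyl]boronic acid | OB(O)c1ccc(OCc2ccccc2)cc1 | starting material
18 | (2S,3S)-5,7-bis(benzyloxy)-2-[4-(benzyloxy)phenyl]-3-{2-(benzyloxy)-5-[5-(benzyloxy)-7-methoxy-4-oxo-4H-chromen-2-yl]phenyl}-2,3-dihydro-4H-chromen-4-one (cis epimer, formed in situ) | COc1cc(OCc2ccccc2)c2c(=O)cc(-c3ccc(OCc4ccccc4)c([C@@H]4C(=O)c5c(OCc6ccccc6)cc(OCc6ccccc6)cc5O[C@@H]4c4ccc(OCc6ccccc6)cc4)c3)oc2c1 | intermediate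
19 | (2S,3R)-5,7-bis(benzyloxy)-2-[4-(benzyloxy)phenyl]-3-{2-(benzyloxy)-5-[5-(benzyloxy)-7-methoxy-4-oxo-4H-chromen-2-yl]phenyl}-2,3-dihydro-4H-chromen-4-one | COc1cc(OCc2ccccc2)c2c(=O)cc(-c3ccc(OCc4ccccc4)c([C@H]4C(=O)c5c(OCc6ccccc6)cc(OCc6ccccc6)cc5O[C@@H]4c4ccc(OCc6ccccc6)cc4)c3)oc2c1 | intermediate
20 | (2S,3R)-5,7-dihydroxy-3-[2-hydroxy-5-(5-hydroxy-7-methoxy-4-oxo-4H-chromen-2-yl)phenyl]-2-(4-hydroxyphenyl)-2,3-dihydro-4H-chromen-4-one | COc1cc(O)c2c(=O)cc(-c3ccc(O)c([C@H]4C(=O)c5c(O)cc(O)cc5O[C@@H]4c4ccc(O)cc4)c3)oc2c1 | target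

**Totals**
Total step count: 11. Longest linear sequence: 8 steps (3, 5, 6, 7, 8, 9, 10, 11).

**Steps most likely to fail**

Step 9 (Proposed new method). The carbene may be used up by C–H insertion into its own ortho benzyloxy methylene or by self-reaction before the enol ether traps it, or the cyclopropane may open at an outer bond and so fail to expand the ring. The fallback uses known chemistry only, sets out from 5 and comes back at 16. Claisen–Schmidt condensation of 5 with commercial 4-(benzyloxy)-3-bromobenzaldehyde (KOH, EtOH) should give (E)-1-[2-(benzyloxy)-6-hydroxy-4-methoxyphenyl]-3-[4-(benzyloxy)-3-bromophenyl]prop-2-en-1-one F1. Iodine/DMSO cyclisation would give 5-(benzyloxy)-2-[4-(benzyloxy)-3-bromophenyl]-7-methoxy-4H-chromen-4-one F2, and Miyaura borylation (B2pin2, Pd(dppf)Cl2, KOAc, dioxane) the boronate 5-(benzyloxy)-2-[4-(benzyloxy)-3-(4,4,5,5-tetramethyl-1,3,2-dioxaborolan-2-yl)phenyl]-7-methoxy-4H-chromen-4-one F3. In parallel, commercial 1-[2,4-bis(benzyloxy)-6-hydroxyphenyl]ethan-1-one and DMF dimethyl acetal would give the enaminone (E)-1-[2,4-bis(benzyloxy)-6-hydroxyphenyl]-3-(dimethylamino)prop-2-en-1-one F4, which iodine closes to 5,7-bis(benzyloxy)-3-iodo-4H-chromen-4-one F5. Suzuki–Miyaura coupling of F3 with F5 (Pd(PPh3)4, aq. Na2CO3, DME) should then give 16.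

Step 10. Insertion into the α-aryl-substituted, electron-rich chromone may be sluggish, so that protodeboronation of the boronic acid or base-induced opening of the chromone wins, or facial selectivity at C-2 may be poor. The fallback sets out from 16 and comes back at 19. Aqueous NaOH in EtOH should cleave the 2-unsubstituted chromone, with loss of C-2, to the deoxybenzoin 1-[2,4-bis(benzyloxy)-6-hydroxyphenyl]-2-{2-(benzyloxy)-5-[5-(benzyloxy)-7-methoxy-4-oxo-4H-chromen-2-yl]phenyl}ethan-1-one F6. Condensation of F6 with 4-(benzyloxy)benzaldehyde (piperidine, EtOH, reflux; Knoevenagel then oxa-Michael closure) should give the racemic trans-2,3-diarylchromanone, that is 19 together with its mirror image (2R,3S)-5,7-bis(benzyloxy)-2-[4-(benzyloxy)phenyl]-3-{2-(benzyloxy)-5-[5-(benzyloxy)-7-methoxy-4-oxo-4H-chromen-2-yl]phenyl}-2,3-dihydro-4H-chromen-4-one F7. Preparative chromatography on a chiral stationary phase would deliver 19, and F7 would be returned to the racemate with base (retro-oxa-Michael/oxa-Michael) and recycled.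

Step 8. Hypochlorite may chlorinate the alkoxy-rich flavone A ring instead of, or as well as, the amidine nitrogen atoms, and the diazirine may decompose during isolation. The fallback keeps the one-carbon ring expansion but avoids the diazirine; it sets out from 3 and comes back at 16. Dibromocarbene (CHBr3, KOtBu, pentane–THF, −20 °C → rt) should add to the enol ether of 3 and ring-expand to 5,7-bis(benzyloxy)-3-bromo-4H-chromen-4-one F8. Suzuki–Miyaura coupling of F8 with the boronate F3 (made from 5 as described under step 9) would then give 16.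

**Further compounds**
F1 | step 9 | (E)-1-[2-(benzyloxy)-6-hydroxy-4-methoxyphenyl]-3-[4-(benzyloxy)-3-bromophenyl]prop-2-en-1-one | COc1cc(O)c(C(=O)/C=C/c2ccc(OCc3ccccc3)c(Br)c2)c(OCc2ccccc2)c1
F2 | step 9 | 5-(benzyloxy)-2-[4-(benzyloxy)-3-bromophenyl]-7-methoxy-4H-chromen-4-one | COc1cc(OCc2ccccc2)c2c(=O)cc(-c3ccc(OCc4ccccc4)c(Br)c3)oc2c1
F3 | step 9 | 5-(benzyloxy)-2-[4-(benzyloxy)-3-(4,4,5,5-tetramethyl-1,3,2-dioxaborolan-2-yl)phenyl]-7-methoxy-4H-chromen-4-one | COc1cc(OCc2ccccc2)c2c(=O)cc(-c3ccc(OCc4ccccc4)c(B4OC(C)(C)C(C)(C)O4)c3)oc2c1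
F4 | step 9 | (E)-1-[2,4-bis(benzyloxy)-6-hydroxyphenyl]-3-(dimethylamino)prop-2-en-1-one | CN(C)/C=C/C(=O)c1c(O)cc(OCc2ccccc2)cc1OCc1ccccc1
F5 | step 9 | 5,7-bis(benzyloxy)-3-iodo-4H-chromen-4-one | O=c1c(I)coc2cc(OCc3ccccc3)cc(OCc3ccccc3)c12
F6 | step 10 | 1-[2,4-bis(benzyloxy)-6-hydroxyphenyl]-2-{2-(benzyloxy)-5-[5-(benzyloxy)-7-methoxy-4-oxo-4H-chromen-2-yl]phenyl}ethan-1-one | COc1cc(OCc2ccccc2)c2c(=O)cc(-c3ccc(OCc4ccccc4)c(CC(=O)c4c(O)cc(OCc5ccccc5)cc4OCc4ccccc4)c3)oc2c1
F7 | step 10 | (2R,3S)-5,7-bis(benzyloxy)-2-[4-(benzyloxy)phenyl]-3-{2-(benzyloxy)-5-[5-(benzyloxy)-7-methoxy-4-oxo-4H-chromen-2-yl]phenyl}-2,3-dihydro-4H-chromen-4-one | COc1cc(OCc2ccccc2)c2c(=O)cc(-c3ccc(OCc4ccccc4)c([C@@H]4C(=O)c5c(OCc6ccccc6)cc(OCc6ccccc6)cc5O[C@H]4c4ccc(OCc6ccccc6)cc4)c3)oc2c1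
F8 | step 8 | 5,7-bis(benzyloxy)-3-bromo-4H-chromen-4-one | O=c1c(Br)coc2cc(OCc3ccccc3)cc(OCc3ccccc3)c12
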